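**Assumption and abbreviations:** locants C1–C20 are cembrane numbers of the target (C1 = ring CH carrying the lactone α‑carbon C15; C16 = lactone C=O; C17 = methyl on C15; C3 = lactone O–CH; C4 = carbinol carbon with methyl C18; C7 = allylic carbinol; C8 carries methylidene C19; C11/C12 = oxirane, methyl C20 on C12). Ox = (2S,3S)-3-(3-iodobut-3-en-1-yl)-2-methyloxiran-2-yl, PMB = 4-methoxybenzyl, TES = triethylsilyl. Chiral ligands and catalysts are bought.

## Retrosynthetic overview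

1. Target ⇐ desilylation and C7 correction (oxidation, CBS reduction) ⇐ 14‑membered ring closed last at C7–C8 by intramolecular NiCl2/CrCl2 alkenyl iodide–aldehyde coupling of 32.
2. Lactone of 32 ⇐ acrylate ring-closing metathesis, CuH conjugate reduction (C1), enolate methylation (C15); C4 carbinol ⇐ matched Sharpless epoxidation of the C3 allylic alcohol and hydride opening at C5.
3. Key C2–C3 bond: intermolecular Keck asymmetric carbonyl allylation of East enal 21 (C3–C7) with West 2‑substituted allylstannane 17 (C8–C14, C1, C2).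
4. 17 ⇐ pent-4-yn-1-ol (hydroiodination, Johnson–Claisen, Mannich methylenation, Shi epoxidation); 21 ⇐ propane-1,3-diol (Wittig).
5. Ring order: C11–C12 oxirane (step 10) → six-membered lactone (step 21) → 14‑membered carbocycle (step 26).

## Route

### West fragment

Step 1
Reactants: 1 pent-4-yn-1-ol
Product: 2 4-iodopent-4-en-1-ol
Conditions: NaI, Me3SiCl, H2O, MeCN, 0 °C to rt
Reagents that add atoms: sodium iodide, [Na+].[I-]
Why: Markovnikov hydroiodination of the terminal alkyne by hydrogen iodide generated in the flask gives the 2-iodo-1-alkene selectively and creates no stereocentre.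

Step 2
Reactants: 2 4-iodopent-4-en-1-ol
Product: 3 4-iodopent-4-enal
Conditions: Dess–Martin periodinane, NaHCO3, CH2Cl2, 0 °C to rt
Reagents that add atoms: none
Why: Dess–Martin oxidation converts the primary alcohol into the aldehyde under buffered neutral conditions that leave the alkenyl iodide untouched.

Step 3
Reactants: 3 4-iodopent-4-enal
Product: 4 rac-6-iodo-2-methylhepta-1,6-dien-3-ol
Conditions: CH2=C(CH3)MgBr, THF, −78 °C; aq. NH4Cl
Reagents that add atoms: isopropenylmagnesium bromide, CC(=C)[Mg]Br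
Why: Grignard 1,2-addition to the aldehyde at low temperature is far faster than iodine–magnesium exchange, and the racemic carbinol centre is erased in the next step.

Step 4
Reactants: 4 rac-6-iodo-2-methylhepta-1,6-dien-3-ol
Product: 6 ethyl (4E)-8-iodo-4-methylnona-4,8-dienoate, via mixed ketene acetal 5 (not isolated)
Conditions: CH3C(OEt)3 (excess), EtCO2H (cat.), 140 °C, ethanol distilled off
Reagents that add atoms: triethyl orthoacetate, CCOC(C)(OCC)OCC
Why: Johnson–Claisen orthoester rearrangement through a chair transition state with the carbinol substituent equatorial forms the C13–C14 bond and the (E)-trisubstituted C11=C12 alkene (typically above 95:5).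

Step 5
Reactants: 6 ethyl (4E)-8-iodo-4-methylnona-4,8-dienoate
Product: 7 (4E)-8-iodo-4-methylnona-4,8-dienal
Conditions: iBu2AlH, CH2Cl2, −78 °C
Reagents that add atoms: none
Why: Partial hydride reduction of the ester at −78 °C stops at the tetrahedral aluminium hemiacetal, which releases the aldehyde on work-up.

Step 6
Reactants: 7 (4E)-8-iodo-4-methylnona-4,8-dienal
Product: 8 (5E)-9-iodo-1-methoxy-5-methyldeca-1,5,9-triene (mixture of enol ether isomers at C1)
Conditions: MeOCH2PPh3Cl, KN(SiMe3)2, THF, 0 °C to rt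
Reagents that add atoms: (methoxymethyl)triphenylphosphonium chloride, COC[P+](c1ccccc1)(c1ccccc1)c1ccccc1.[Cl-]
Why: Wittig olefination with the methoxymethylene ylide adds the one carbon needed, and the enol ether geometry is irrelevant.

Step 7
Reactants: 8 (5E)-9-iodo-1-methoxy-5-methyldeca-1,5,9-triene
Product: 9 (5E)-9-iodo-5-methyldeca-5,9-dienal
Conditions: 2 M aq. HCl, THF, rt
Reagents that add atoms: water, O
Why: Acid-catalysed enol ether hydrolysis unmasks the homologated aldehyde without touching the alkenyl iodide or the trisubstituted alkene.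

Step 8
Reactants: 9 (5E)-9-iodo-5-methyldeca-5,9-dienal
Product: 11 (5E)-9-iodo-5-methyl-2-methylidenedeca-5,9-dienal, via Mannich base 10 (not isolated)
Conditions: CH2=NMe2 iodide (Eschenmoser salt), Et3N, CH2Cl2, rt
Reagents that add atoms: N,N-dimethylmethaniminium iodide, C[N+](C)=C.[I-]
Why: Mannich reaction of the aldehyde with the iminium salt followed by elimination of dimethylamine (Mannich α-methylenation) installs the 2-methylidene group of the future allyl unit.

Step 9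
Reactants: 11 (5E)-9-iodo-5-methyl-2-methylidenedeca-5,9-dienal
Product: 12 (5E)-9-iodo-5-methyl-2-methylidenedeca-5,9-dien-1-ol
Conditions: NaBH4, CeCl3·7H2O, MeOH, 0 °C
Reagents that add atoms: none
Why: Luche reduction gives clean 1,2-reduction of the enal to the 2-substituted allylic alcohol.

Step 10
Reactants: 12 (5E)-9-iodo-5-methyl-2-methylidenedeca-5,9-dien-1-ol
Product: 13 4-[(2S,3S)-3-(3-iodobut-3-en-1-yl)-2-methyloxiran-2-yl]-2-methylidenebutan-1-ol
Conditions: L-fructose-derived Shi ketone (30 mol %), KHSO5 (as 2KHSO5·KHSO4·K2SO4), K2CO3, Bu4NHSO4, MeCN/CH2(OMe)2/aq. Na2B4O7 buffer, 0 °C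
Reagents that add atoms: potassium peroxymonosulfate, [K+].[O-]S(=O)(=O)OO
Why: Shi asymmetric epoxidation reacts only at the electron-rich (E)-trisubstituted alkene and, through the spiro transition state of the L-fructose-derived dioxirane, gives the trans (11S,12S)-oxirane, the mirror image of the (R,R) sense of the D-fructose-derived ketone.

Step 11
Reactants: 13 4-[(2S,3S)-3-(3-iodobut-3-en-1-yl)-2-methyloxiran-2-yl]-2-methylidenebutan-1-ol
Product: 15 (2S,3S)-2-[3-(bromomethyl)but-3-en-1-yl]-3-(3-iodobut-3-en-1-yl)-2-methyloxirane, via allylic mesylate 14 (not isolated)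
Conditions: MsCl, Et3N, THF, 0 °C; then LiBr, 0 °C to rt
Reagents that add atoms: lithium bromide, [Li+].[Br-]
Why: Mesylation followed by SN2 displacement with bromide converts the allylic alcohol into the allylic bromide under non-acidic conditions that the oxirane tolerates.

Step 12
Reactants: 15 (2S,3S)-2-[3-(bromomethyl)but-3-en-1-yl]-3-(3-iodobut-3-en-1-yl)-2-methyloxirane
Product: 17 tributyl(2-methylidene-4-Ox-butyl)stannane, via allylzinc bromide 16 (not isolated)
Conditions: Zn dust, Bu3SnCl, THF/sat. aq. NH4Cl, rt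
Reagents that add atoms: tributyltin chloride, CCCC[Sn](Cl)(CCCC)CCCC
Why: Zinc-mediated Barbier-type stannylation traps the allylzinc with the tin chloride, only one stannane can form because both allyl termini are CH2, and zinc does not insert into the alkenyl iodide.

### East fragment

Step 13
Reactants: 18 propane-1,3-diol
Product: 19 3-[(4-methoxyphenyl)methoxy]propan-1-ol
Conditions: NaH, PMBCl, Bu4NI (cat.), THF, 0 °C to rt (diol in excess)
Reagents that add atoms: 4-methoxybenzyl chloride, COc1ccc(CCl)cc1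
Why: Williamson etherification of the monosodium alkoxide of an excess of the diol gives the mono-PMB ether.

Step 14
Reactants: 19 3-[(4-methoxyphenyl)methoxy]propan-1-ol
Product: 20 3-[(4-methoxyphenyl)methoxy]propanal
Conditions: Dess–Martin periodinane, NaHCO3, CH2Cl2, rt
Reagents that add atoms: none
Why: Dess–Martin oxidation gives the β-alkoxy aldehyde without base-induced elimination.

Step 15
Reactants: 20 3-[(4-methoxyphenyl)methoxy]propanal
Product: 21 (2E)-5-[(4-methoxyphenyl)methoxy]-2-methylpent-2-enal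
Conditions: Ph3P=C(CH3)CHO, toluene, 100 °C
Reagents that add atoms: 2-(triphenylphosphoranylidene)propanal, CC(C=O)=P(c1ccccc1)(c1ccccc1)c1ccccc1
Why: Wittig olefination with the stabilised formyl ylide gives the (E)-2-methyl enal (above 95:5).

### Fragment union and completion

Step 16
Reactants: 17 tributyl(2-methylidene-4-Ox-butyl)stannane; 21 (2E)-5-[(4-methoxyphenyl)methoxy]-2-methylpent-2-enal
Product: 22 (3E,5R)-4-methyl-7-methylidene-9-Ox-1-(PMB-oxy)non-3-en-5-ol
Conditions: (R)-BINOL (20 mol %), Ti(OiPr)4 (10 mol %), 4 Å MS, CH2Cl2, −20 °C; aq. NaHCO3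
Reagents that add atoms: none
Why: Keck catalytic asymmetric carbonyl allylation joins the two fragments at C2–C3, the (R)-BINOL–titanium Lewis acid exposing one face of the enal to the 2-substituted allylstannane in an open SE2' transition state so that C3 is set as R (the sense given by (R)-BINOL when the aldehyde substituent outranks the allyl carbon).

Step 17
Reactants: 22 (3E,5R)-4-methyl-7-methylidene-9-Ox-1-(PMB-oxy)non-3-en-5-ol
Product: 23 (1R)-3-methylidene-5-Ox-1-{(2R,3R)-2-methyl-3-[2-(PMB-oxy)ethyl]oxiran-2-yl}pentan-1-ol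
Conditions: Ti(OiPr)4, D-(−)-diisopropyl tartrate, t-BuOOH, 4 Å MS, CH2Cl2, −20 °C
Reagents that add atoms: tert-butyl hydroperoxide, CC(C)(C)OO
Why: Sharpless asymmetric epoxidation in the matched sense, in which the (3R) allylic alcohol is the fast-reacting enantiomer with the D-(−)-tartrate and gives the erythro (3R,4R,5R) epoxy alcohol, sets C4, leaves any (3S) epimer from step 16 unreacted and does not touch the homoallylic or isolated alkenes.

Step 18
Reactants: 23 (1R)-3-methylidene-5-Ox-1-{(2R,3R)-2-methyl-3-[2-(PMB-oxy)ethyl]oxiran-2-yl}pentan-1-ol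
Product: 24 (4S,5R)-4-methyl-7-methylidene-9-Ox-1-(PMB-oxy)nonane-4,5-diol
Conditions: LiBH4, Ti(OiPr)4, THF, 0 °C to rt
Reagents that add atoms: none
Why: Hydroxyl-directed reductive epoxide opening delivers hydride by SN2 attack at the less substituted C5 of the titanium-bound epoxy alcohol, so the C4–O bond stays and C4 becomes the (S) tertiary alcohol, while the unanchored C11–C12 oxirane reacts far more slowly.

Step 19
Reactants: 24 (4S,5R)-4-methyl-7-methylidene-9-Ox-1-(PMB-oxy)nonane-4,5-diol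
Product: 25 (4S,5R)-4-hydroxy-4-methyl-7-methylidene-9-Ox-1-(PMB-oxy)nonan-5-yl prop-2-enoate
Conditions: CH2=CHCOCl, iPr2NEt, CH2Cl2, −78 to 0 °C
Reagents that add atoms: acryloyl chloride, C=CC(=O)Cl
Why: Chemoselective O-acylation esterifies the secondary C3 hydroxyl while the hindered tertiary C4 hydroxyl does not react.

Step 20
Reactants: 25 (4S,5R)-4-hydroxy-4-methyl-7-methylidene-9-Ox-1-(PMB-oxy)nonan-5-yl prop-2-enoate
Product: 26 (4S,5R)-4-methyl-7-methylidene-9-Ox-1-(PMB-oxy)-4-(TES-oxy)nonan-5-yl prop-2-enoate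
Conditions: Et3SiOTf, 2,6-lutidine, CH2Cl2, −78 °C
Reagents that add atoms: triethylsilyl trifluoromethanesulfonate, CC[Si](CC)(CC)OS(=O)(=O)C(F)(F)F
Why: Silylation with the silyl triflate and a hindered base protects the tertiary alcohol at −78 °C faster than the oxirane can be activated.

Step 21
Reactants: 26 (4S,5R)-4-methyl-7-methylidene-9-Ox-1-(PMB-oxy)-4-(TES-oxy)nonan-5-yl prop-2-enoate
Product: 27 (6R)-4-(2-Ox-ethyl)-6-[(2S)-5-(PMB-oxy)-2-(TES-oxy)pentan-2-yl]-5,6-dihydro-2H-pyran-2-one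
Conditions: second-generation Grubbs catalyst (H2IMes)(PCy3)Cl2Ru=CHPh (10 mol %), toluene, 80 °C, 0.005 M
Reagents that add atoms: none
Why: Ring-closing metathesis between the acrylate and the 1,1-disubstituted alkene closes the six-membered unsaturated lactone with loss of ethene, the alkenyl iodide being too hindered to engage.

Step 22
Reactants: 27 (6R)-4-(2-Ox-ethyl)-6-[(2S)-5-(PMB-oxy)-2-(TES-oxy)pentan-2-yl]-5,6-dihydro-2H-pyran-2-one
Product: 28 (4R,6R)-4-(2-Ox-ethyl)-6-[(2S)-5-(PMB-oxy)-2-(TES-oxy)pentan-2-yl]oxan-2-one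
Conditions: Cu(OAc)2·H2O (5 mol %), 1,2-bis(diphenylphosphino)benzene (5 mol %), (EtO)2MeSiH, t-BuOH, toluene, rt
Reagents that add atoms: none
Why: Copper hydride conjugate reduction adds hydride to C1 of the half-chair lactone from the face opposite the bulky C3 substituent, which places the C14 chain cis to it (1R), and this soft phosphine-ligated hydride is expected to leave the alkenyl iodide, oxirane and unactivated alkene alone.

Step 23
Reactants: 28 (4R,6R)-4-(2-Ox-ethyl)-6-[(2S)-5-(PMB-oxy)-2-(TES-oxy)pentan-2-yl]oxan-2-one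
Product: 30 (3S,4R,6R)-3-methyl-4-(2-Ox-ethyl)-6-[(2S)-5-(PMB-oxy)-2-(TES-oxy)pentan-2-yl]oxan-2-one, via lithium enolate 29 (not isolated)
Conditions: LiN(iPr)2, THF, −78 °C; MeI, −78 to −40 °C
Reagents that add atoms: iodomethane, CI
Why: Lactone enolate alkylation brings methyl iodide in anti to the adjacent C1 substituent and gives the 3,4-trans (15S) methyl lactone, which is also the all-equatorial thermodynamic isomer.

Step 24
Reactants: 30 (3S,4R,6R)-3-methyl-4-(2-Ox-ethyl)-6-[(2S)-5-(PMB-oxy)-2-(TES-oxy)pentan-2-yl]oxan-2-one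
Product: 31 (3S,4R,6R)-6-[(2S)-5-hydroxy-2-(TES-oxy)pentan-2-yl]-3-methyl-4-(2-Ox-ethyl)oxan-2-one
Conditions: DDQ, CH2Cl2/aq. NaH2PO4–Na2HPO4 buffer (pH 7), 0 °C
Reagents that add atoms: none
Why: Oxidative PMB ether cleavage under buffered conditions frees the primary alcohol without affecting the silyl ether, oxirane, lactone or alkenyl iodide.

Step 25
Reactants: 31 (3S,4R,6R)-6-[(2S)-5-hydroxy-2-(TES-oxy)pentan-2-yl]-3-methyl-4-(2-Ox-ethyl)oxan-2-one
Product: 32 (4S)-4-[(2R,4R,5S)-5-methyl-6-oxo-4-(2-Ox-ethyl)oxan-2-yl]-4-(TES-oxy)pentanal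
Conditions: Dess–Martin periodinane, NaHCO3, CH2Cl2, 0 °C to rt
Reagents that add atoms: none
Why: Dess–Martin oxidation gives the aldehyde, which cannot close to a lactol because the C4 oxygen is silylated.

Step 26
Reactants: 32 (4S)-4-[(2R,4R,5S)-5-methyl-6-oxo-4-(2-Ox-ethyl)oxan-2-yl]-4-(TES-oxy)pentanal
Product: 33 (1R,3R,4S,7RS,11S,12S,15S)-11,12-epoxy-7-hydroxy-4-(TES-oxy)cembr-8(19)-en-16,3-olide (C7 epimer mixture)
Conditions: CrCl2 (15 equiv), NiCl2 (1 mol % of the CrCl2), DMSO/THF, rt, 0.003 M, slow addition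
Reagents that add atoms: none
Why: Nozaki–Hiyama–Kishi reaction, in which a nickel-catalysed alkenylchromium species adds chemoselectively to the aldehyde under high dilution, closes the 14-membered ring at C7–C8 and gives the 2-methylidene allylic alcohol directly, C7 forming as an epimer mixture that the next two steps correct.

Step 27
Reactants: 33 (1R,3R,4S,7RS,11S,12S,15S)-11,12-epoxy-7-hydroxy-4-(TES-oxy)cembr-8(19)-en-16,3-olide
Product: 34 (1R,3R,4S,11S,12S,15S)-11,12-epoxy-7-oxo-4-(TES-oxy)cembr-8(19)-en-16,3-olide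
Conditions: Dess–Martin periodinane, NaHCO3, CH2Cl2, 0 °C
Reagents that add atoms: none
Why: Dess–Martin oxidation converges both C7 epimers on one α-methylidene ketone.

Step 28
Reactants: 34 (1R,3R,4S,11S,12S,15S)-11,12-epoxy-7-oxo-4-(TES-oxy)cembr-8(19)-en-16,3-olide
Product: 35 (1R,3R,4S,7R,11S,12S,15S)-11,12-epoxy-7-hydroxy-4-(TES-oxy)cembr-8(19)-en-16,3-olide
Conditions: (S)-2-methyl-CBS-oxazaborolidine, catecholborane, toluene, −78 °C
Reagents that add atoms: none
Why: Corey–Bakshi–Shibata reduction, in which the (S)-oxazaborolidine treats the α-branched alkenyl group as the large substituent, delivers hydride in a 1,2-sense to give the (7R) allylic alcohol, as for the (R) alcohols obtained from enones with this catalyst.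

Step 29
Reactants: 35 (1R,3R,4S,7R,11S,12S,15S)-11,12-epoxy-7-hydroxy-4-(TES-oxy)cembr-8(19)-en-16,3-olide
Product: 36 (1R,3R,4S,7R,11S,12S,15S)-11,12-epoxy-4,7-dihydroxycembr-8(19)-en-16,3-olide (CNP0262409.1)
Conditions: Bu4NF, THF, 0 °C to rt
Reagents that add atoms: none
Why: Fluoride-mediated desilylation removes the triethylsilyl group and leaves the lactone, oxirane and allylic alcohol intact, giving the target.

## Compound list

1 | pent-4-yn-1-ol | C#CCCCO | starting material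
2 | 4-iodopent-4-en-1-ol | C=C(I)CCCO | intermediate
3 | 4-iodopent-4-enal | C=C(I)CCC=O | intermediate
4 | rac-6-iodo-2-methylhepta-1,6-dien-3-ol | C=C(C)C(O)CCC(I)=C | intermediate
5 | 1-ethoxy-1-[(6-iodo-2-methylhepta-1,6-dien-3-yl)oxy]ethene (mixed ketene acetal) | C=C(OCC)OC(C(C)=C)CCC(I)=C | intermediate
6 | ethyl (4E)-8-iodo-4-methylnona-4,8-dienoate | CCOC(=O)CC/C(C)=C/CCC(I)=C | intermediate
7 | (4E)-8-iodo-4-methylnona-4,8-dienal | O=CCC/C(C)=C/CCC(I)=C | intermediate
8 | (5E)-9-iodo-1-methoxy-5-methyldeca-1,5,9-triene (C1 isomer mixture) | COC=CCC/C(C)=C/CCC(I)=C | intermediate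
9 | (5E)-9-iodo-5-methyldeca-5,9-dienal | O=CCCC/C(C)=C/CCC(I)=C | intermediate
10 | (5E)-2-[(dimethylamino)methyl]-9-iodo-5-methyldeca-5,9-dienal (Mannich base) | CN(C)CC(C=O)CC/C(C)=C/CCC(I)=C | intermediate
11 | (5E)-9-iodo-5-methyl-2-methylidenedeca-5,9-dienal | C=C(C=O)CC/C(C)=C/CCC(I)=C | intermediate
12 | (5E)-9-iodo-5-methyl-2-methylidenedeca-5,9-dien-1-ol | C=C(CO)CC/C(C)=C/CCC(I)=C | intermediate
13 | 4-[(2S,3S)-3-(3-iodobut-3-en-1-yl)-2-methyloxiran-2-yl]-2-methylidenebutan-1-ol | C=C(I)CC[C@@H]1O[C@@]1(C)CCC(=C)CO | intermediate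
14 | 2-methylidene-4-Ox-butyl methanesulfonate | C=C(I)CC[C@@H]1O[C@@]1(C)CCC(=C)COS(C)(=O)=O | intermediate
15 | (2S,3S)-2-[3-(bromomethyl)but-3-en-1-yl]-3-(3-iodobut-3-en-1-yl)-2-methyloxirane | C=C(I)CC[C@@H]1O[C@@]1(C)CCC(=C)CBr | intermediate
16 | bromo(2-methylidene-4-Ox-butyl)zinc | C=C(I)CC[C@@H]1O[C@@]1(C)CCC(=C)C[Zn]Br | intermediate
17 | tributyl(2-methylidene-4-Ox-butyl)stannane | C=C(I)CC[C@@H]1O[C@@]1(C)CCC(=C)C[Sn](CCCC)(CCCC)CCCC | intermediate
18 | propane-1,3-diol | OCCCO | starting material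
19 | 3-[(4-methoxyphenyl)methoxy]propan-1-ol | COc1ccc(COCCCO)cc1 | intermediate
20 | 3-[(4-methoxyphenyl)methoxy]propanal | COc1ccc(COCCC=O)cc1 | intermediate
21 | (2E)-5-[(4-methoxyphenyl)methoxy]-2-methylpent-2-enal | COc1ccc(COCC/C=C(\C)C=O)cc1 | intermediate
22 | (3E,5R)-4-methyl-7-methylidene-9-Ox-1-(PMB-oxy)non-3-en-5-ol | C=C(I)CC[C@@H]1O[C@@]1(C)CCC(=C)C[C@@H](O)/C(C)=C/CCOCc2ccc(OC)cc2 | intermediate
23 | (1R)-3-methylidene-5-Ox-1-{(2R,3R)-2-methyl-3-[2-(PMB-oxy)ethyl]oxiran-2-yl}pentan-1-ol | C=C(I)CC[C@@H]1O[C@@]1(C)CCC(=C)C[C@@H](O)[C@@]2(C)O[C@@H]2CCOCc3ccc(OC)cc3 | intermediate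
24 | (4S,5R)-4-methyl-7-methylidene-9-Ox-1-(PMB-oxy)nonane-4,5-diol | C=C(I)CC[C@@H]1O[C@@]1(C)CCC(=C)C[C@@H](O)[C@@](C)(O)CCCOCc2ccc(OC)cc2 | intermediate
25 | (4S,5R)-4-hydroxy-4-methyl-7-methylidene-9-Ox-1-(PMB-oxy)nonan-5-yl prop-2-enoate | C=C(I)CC[C@@H]1O[C@@]1(C)CCC(=C)C[C@@H](OC(=O)C=C)[C@@](C)(O)CCCOCc2ccc(OC)cc2 | intermediate
26 | (4S,5R)-4-methyl-7-methylidene-9-Ox-1-(PMB-oxy)-4-(TES-oxy)nonan-5-yl prop-2-enoate | C=C(I)CC[C@@H]1O[C@@]1(C)CCC(=C)C[C@@H](OC(=O)C=C)[C@@](C)(O[Si](CC)(CC)CC)CCCOCc2ccc(OC)cc2 | intermediate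
27 | (6R)-4-(2-Ox-ethyl)-6-[(2S)-5-(PMB-oxy)-2-(TES-oxy)pentan-2-yl]-5,6-dihydro-2H-pyran-2-one | C=C(I)CC[C@@H]1O[C@@]1(C)CCC2=CC(=O)O[C@H](C2)[C@@](C)(O[Si](CC)(CC)CC)CCCOCc3ccc(OC)cc3 | intermediate
28 | (4R,6R)-4-(2-Ox-ethyl)-6-[(2S)-5-(PMB-oxy)-2-(TES-oxy)pentan-2-yl]oxan-2-one | C=C(I)CC[C@@H]1O[C@@]1(C)CC[C@H]2CC(=O)O[C@H](C2)[C@@](C)(O[Si](CC)(CC)CC)CCCOCc3ccc(OC)cc3 | intermediate
29 | lithium (4R,6R)-4-(2-Ox-ethyl)-6-[(2S)-5-(PMB-oxy)-2-(TES-oxy)pentan-2-yl]-5,6-dihydro-4H-pyran-2-olate (lithium enolate of 28) | C=C(I)CC[C@@H]1O[C@@]1(C)CC[C@H]2C=C(O[Li])O[C@H](C2)[C@@](C)(O[Si](CC)(CC)CC)CCCOCc3ccc(OC)cc3 | intermediate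
30 | (3S,4R,6R)-3-methyl-4-(2-Ox-ethyl)-6-[(2S)-5-(PMB-oxy)-2-(TES-oxy)pentan-2-yl]oxan-2-one | C=C(I)CC[C@@H]1O[C@@]1(C)CC[C@H]2[C@H](C)C(=O)O[C@H](C2)[C@@](C)(O[Si](CC)(CC)CC)CCCOCc3ccc(OC)cc3 | intermediate
31 | (3S,4R,6R)-6-[(2S)-5-hydroxy-2-(TES-oxy)pentan-2-yl]-3-methyl-4-(2-Ox-ethyl)oxan-2-one | C=C(I)CC[C@@H]1O[C@@]1(C)CC[C@H]2[C@H](C)C(=O)O[C@H](C2)[C@@](C)(O[Si](CC)(CC)CC)CCCO | intermediate
32 | (4S)-4-[(2R,4R,5S)-5-methyl-6-oxo-4-(2-Ox-ethyl)oxan-2-yl]-4-(TES-oxy)pentanal | C=C(I)CC[C@@H]1O[C@@]1(C)CC[C@H]2[C@H](C)C(=O)O[C@H](C2)[C@@](C)(O[Si](CC)(CC)CC)CCC=O | intermediate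
33 | (1R,3R,4S,7RS,11S,12S,15S)-11,12-epoxy-7-hydroxy-4-(TES-oxy)cembr-8(19)-en-16,3-olide | C=C1CC[C@@H]2O[C@@]2(C)CC[C@@H]2C[C@@H](OC(=O)[C@H]2C)[C@@](C)(O[Si](CC)(CC)CC)CCC1O | intermediate
34 | (1R,3R,4S,11S,12S,15S)-11,12-epoxy-7-oxo-4-(TES-oxy)cembr-8(19)-en-16,3-olide | C=C1CC[C@@H]2O[C@@]2(C)CC[C@@H]2C[C@@H](OC(=O)[C@H]2C)[C@@](C)(O[Si](CC)(CC)CC)CCC1=O | intermediate
35 | (1R,3R,4S,7R,11S,12S,15S)-11,12-epoxy-7-hydroxy-4-(TES-oxy)cembr-8(19)-en-16,3-olide | C=C1CC[C@@H]2O[C@@]2(C)CC[C@@H]2C[C@@H](OC(=O)[C@H]2C)[C@@](C)(O[Si](CC)(CC)CC)CC[C@H]1O | intermediate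
36 | (1R,3R,4S,7R,11S,12S,15S)-11,12-epoxy-4,7-dihydroxycembr-8(19)-en-16,3-olide (CNP0262409.1) | C=C1CC[C@@H]2O[C@@]2(C)CC[C@@H]2C[C@@H](OC(=O)[C@H]2C)[C@@](C)(O)CC[C@H]1O | target

## Step count and risks

Total steps: 29. Longest linear sequence: 26 (steps 1–12, then 16–29); the East fragment takes 3 steps (13–15).

The three steps most likely to fail:

**Step 16 (Keck allylation).** The trisubstituted enal is a sluggish electrophile and the stannane is acid-sensitive. Fallback: setting out from allylic bromide 15 and enal 21, a CrCl2-mediated Nozaki–Hiyama carbonyl allylation without any nickel salt (THF, rt, alkenyl iodide untouched) joins the fragments without control at C3 and gives the C3-epimeric homoallylic alcohol F1. F1 is then put through the conditions of step 17, where the Sharpless epoxidation with D-(−)-diisopropyl tartrate acts as a kinetic resolution: only the (3R) epimer is epoxidised, the unreacted (3S) epimer is removed by chromatography, and the route is rejoined at 23 (at the cost of at most half the material).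

**Step 26 (macrocyclisation).** Oligomerisation or slow reaction of the hindered alkenyl iodide is possible. Fallback: setting out from aldehyde 32, Pinnick oxidation (NaClO2, NaH2PO4, 2-methylbut-2-ene, t-BuOH/H2O) gives the carboxylic acid F2. 2,2'-Dipyridyl disulfide and PPh3 convert it into the S-(pyridin-2-yl) thioester F3. A nickel-catalysed reductive ketone coupling of the thioester with the alkenyl iodide (NiBr2(4,4'-di-tert-butyl-2,2'-bipyridine), Cp2ZrCl2, Zn dust, 1,3-dimethylimidazolidin-2-one/THF, high dilution) closes the ring as the ketone and comes back to the route at enone 34, replacing steps 26 and 27. This coupling is less well precedented for alkenyl iodides than for alkyl iodides.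

**Step 28 (CBS reduction in the macrocycle).** Ring conformation may override catalyst control. Fallback: setting out from enone 34, Luche reduction (NaBH4, CeCl3·7H2O, MeOH, −78 °C) gives 35 together with the (7S)-alcohol F4. After separation, F4 is inverted by a Mitsunobu reaction (4-nitrobenzoic acid, PPh3, diisopropyl azodicarboxylate, toluene, 0 °C) to the (7R) 4-nitrobenzoate F5, whose ester is cleaved (K2CO3, MeOH, 0 °C) to come back to 35.

## Further compounds

F1 | step 16 | (3E,5RS)-4-methyl-7-methylidene-9-Ox-1-(PMB-oxy)non-3-en-5-ol (C3 epimer mixture) | C=C(I)CC[C@@H]1O[C@@]1(C)CCC(=C)CC(O)/C(C)=C/CCOCc2ccc(OC)cc2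
F2 | step 26 | (4S)-4-[(2R,4R,5S)-5-methyl-6-oxo-4-(2-Ox-ethyl)oxan-2-yl]-4-(TES-oxy)pentanoic acid | C=C(I)CC[C@@H]1O[C@@]1(C)CC[C@H]2[C@H](C)C(=O)O[C@H](C2)[C@@](C)(O[Si](CC)(CC)CC)CCC(=O)O
F3 | step 26 | S-(pyridin-2-yl) (4S)-4-[(2R,4R,5S)-5-methyl-6-oxo-4-(2-Ox-ethyl)oxan-2-yl]-4-(TES-oxy)pentanethioate | C=C(I)CC[C@@H]1O[C@@]1(C)CC[C@H]2[C@H](C)C(=O)O[C@H](C2)[C@@](C)(O[Si](CC)(CC)CC)CCC(=O)Sc3ccccn3
F4 | step 28 | (1R,3R,4S,7S,11S,12S,15S)-11,12-epoxy-7-hydroxy-4-(TES-oxy)cembr-8(19)-en-16,3-olide | C=C1CC[C@@H]2O[C@@]2(C)CC[C@@H]2C[C@@H](OC(=O)[C@H]2C)[C@@](C)(O[Si](CC)(CC)CC)CC[C@@H]1O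
F5 | step 28 | (1R,3R,4S,7R,11S,12S,15S)-11,12-epoxy-7-[(4-nitrobenzoyl)oxy]-4-(TES-oxy)cembr-8(19)-en-16,3-olide | C=C1CC[C@@H]2O[C@@]2(C)CC[C@@H]2C[C@@H](OC(=O)[C@H]2C)[C@@](C)(O[Si](CC)(CC)CC)CC[C@H]1OC(=O)c3ccc(cc3)[N+](=O)[O-]
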